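## Retrosynthetic overview

- The free CO2H and C5-OH are tied up as the 1,5-lactone and the phenols as acetates. The C3 caffeate and then the C4 p-coumarate are installed by two separate esterifications.
- The lactone and its trans C4-O/C5-O pair come from a cyclohex-4-ene. A hydroxyl-directed epoxidation is followed by opening of the oxirane at C5 by the C1 ester carbonyl from the opposite face.
- The cyclohexene is cut at C1–C2 and C3–C4. One piece is trimethyl(vinyloxy)silane (C2, C3 and the C3 oxygen). The other is an acyclic, auxiliary-bound (Z)-5-silylpent-4-enoic 2-keto ester (C4, C5, C6, C1 and the carboxyl). They are joined by a Mukaiyama aldol that runs on into a vinylsilane closure on the same titanium.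
- Enabling feature: on the cyclohexane ring the oxygens on C1 and C3 are cis-1,3, with the C2 methylene between them, and C1 also carries the carboxyl. This is the aldol retron of an α-keto ester plus acetaldehyde. Its three oxygens (O on C1, O on C3, ester C=O) fit one titanium. The trans C4-O/C5-O pair, with C5-O cis to the carboxyl, is the retron of a C4=C5 alkene.
- Ring order: carbocycle (step 5), oxirane (step 6, temporary), γ-lactone (step 8, temporary, reopened in step 10).

Key step: step 5

Remark: ring atoms carry quinic acid numbers (C1: OH and CO2H; C3: caffeate; C4: p-coumarate; C5: free OH). The two O-acetylated cinnamic acids are taken as purchasable; otherwise each is one acetylation away from caffeic or p-coumaric acid.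

## Route

Step 1
Reactants: 1 glyoxylic acid monohydrate; 2 trans-2-phenylcyclohexan-1-ol (the enantiomer that gives the (2R) aldolate 9 in step 5)
Product: 3 trans-2-phenylcyclohexyl glyoxylate
Conditions: p-toluenesulfonic acid (cat.), toluene, reflux, Dean-Stark trap
Reagents that add atoms: none
Why: Fischer esterification with azeotropic removal of water is the standard entry to glyoxylates of secondary alcohols and leaves both stereocentres of the auxiliary untouched.

Step 2
Reactants: 3 trans-2-phenylcyclohexyl glyoxylate; 4 3-bromo-1-(trimethylsilyl)prop-1-yne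
Product: 5 trans-2-phenylcyclohexyl 2-hydroxy-5-(trimethylsilyl)pent-4-ynoate (both carbinol epimers)
Conditions: Zn dust, THF, 0 °C to rt; then H2O
Reagents that add atoms: none
Why: In this zinc Barbier propargylation the silyl-bearing allenylzinc species reacts through its CH2 terminus (SE2') to give the homopropargylic alcohol, and the new carbinol centre does not matter because step 4 oxidises it.

Step 3
Reactants: 5 trans-2-phenylcyclohexyl 2-hydroxy-5-(trimethylsilyl)pent-4-ynoate
Product: 6 trans-2-phenylcyclohexyl (Z)-2-hydroxy-5-(trimethylsilyl)pent-4-enoate (both carbinol epimers)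
Conditions: H2 (1 atm), Pd/CaCO3 poisoned with Pb(OAc)2, quinoline, EtOAc, rt
Reagents that add atoms: none
Why: Syn semihydrogenation of a silyl alkyne on poisoned palladium should stop at the (Z)-vinylsilane, the geometry an endocyclic closure needs.

Step 4
Reactants: 6 trans-2-phenylcyclohexyl (Z)-2-hydroxy-5-(trimethylsilyl)pent-4-enoate
Product: 7 trans-2-phenylcyclohexyl (Z)-2-oxo-5-(trimethylsilyl)pent-4-enoate
Conditions: Dess-Martin periodinane, CH2Cl2, 0 °C to rt
Reagents that add atoms: none
Why: Dess-Martin oxidation under neutral conditions turns the α-hydroxy ester into the α-keto ester without moving the β,γ-double bond into conjugation.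

Step 5
Reactants: 7 trans-2-phenylcyclohexyl (Z)-2-oxo-5-(trimethylsilyl)pent-4-enoate; 8 trimethyl(vinyloxy)silane
Product: 10 trans-2-phenylcyclohexyl (1R,5R)-1,5-dihydroxycyclohex-3-ene-1-carboxylate, via titanium aldolate 9 (not isolated)
Conditions: TiCl4 (2.2 equiv), 2,6-di-tert-butyl-4-methylpyridine (0.5 equiv), CH2Cl2, −78 °C; slow addition of 8 (1.05 equiv); −78 to −30 °C; then H2O
Reagents that add atoms: none
Why: Proposed new method: TiCl4 holds keto ester 7 as a five-membered s-cis chelate, the phenyl ring of the auxiliary (enantiomer as required) covers the Si face, and enol silane 8 adds to the Re face of the ketone (Mukaiyama aldol, loss of Me3SiCl), which forms C1–C2 and sets C1 as R. In alkoxide 9 the titanium keeps the new aldehyde oxygen bound (six-membered O–Ti–O chelate, made more electrophilic by the second equivalent of TiCl4), and the (Z)-vinylsilane arm attacks this aldehyde through its silicon-bearing carbon; the β-silyl cation then loses Me3SiCl, which forms C3–C4 and leaves C4=C5. The carbocycle closes 6-endo-trig at the vinylsilane and exo at the carbonyl group. Because the oxygens on C1 and C3 sit on one titanium while the ring forms (bicyclo[3.3.1] array), they must end cis-1,3, so the chelate sets C3 as R. The closest known reaction types are the Mukaiyama aldol-Prins cascade of enol ethers onto internal silane nucleophiles, auxiliary-controlled additions to chelated 2-phenylcyclohexyl glyoxylates and keto esters, and silyl-Prins closures of (Z)-vinylsilanes; the new element is their merger into a carbocyclic [4+2] annulation. The step needs ketone before aldehyde (two-point binding of the 1,2-dicarbonyl), the internal arm before a second enol silane (slow addition of barely one equivalent of 8), ipso attack (the β-silicon effect rules out the five-membered ring), and no protodesilylation (hindered pyridine base).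

Step 6
Reactants: 10 trans-2-phenylcyclohexyl (1R,5R)-1,5-dihydroxycyclohex-3-ene-1-carboxylate
Product: 11 the C4,C5-epoxide of 10, with C1-OH, C3-OH and the oxirane oxygen all on one face and the ester on the other
Conditions: VO(acac)2 (2 mol %), t-BuOOH (1.3 equiv), CH2Cl2, 0 °C to rt
Reagents that add atoms: tert-butyl hydroperoxide, CC(C)(C)OO
Why: In this hydroxyl-directed vanadium epoxidation the allylic C3-OH and the homoallylic C1-OH lie on the same face and deliver the oxygen to that face, which sets C4 and C5.

Step 7
Reactants: 11 the C4,C5-epoxide of 10; 12 (E)-3,4-diacetoxycinnamic acid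
Product: 13 the C3 (E)-3,4-diacetoxycinnamate of 11
Conditions: N,N'-dicyclohexylcarbodiimide, 4-(dimethylamino)pyridine (0.1 equiv), CH2Cl2, 0 °C to rt
Reagents that add atoms: none
Why: Steglich esterification acylates the secondary C3-OH and not the tertiary C1-OH; the oxirane is syn to C3-O, so a Payne shift is geometrically excluded and no stereocentre is touched.

Step 8
Reactants: 13 the C3 (E)-3,4-diacetoxycinnamate of 11
Product: 14 3-O-[(E)-3,4-diacetoxycinnamoyl]quinic acid 1,5-lactone
Conditions: CF3CO2H (0.5 equiv), CH2Cl2 saturated with H2O, 0 °C to rt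
Reagents that add atoms: water, O
Why: This is the acid-catalysed 5-exo lactonisation of a γ,δ-epoxy ester: the ester carbonyl is the only nucleophile on the face opposite the oxirane, it opens C5 with inversion in the trans-diaxial (Fürst-Plattner) sense, and water collapses the dioxocarbenium ion and releases auxiliary 2, so C5-O ends cis to the carboxyl and C4-OH keeps its configuration.

Step 9
Reactants: 14 3-O-[(E)-3,4-diacetoxycinnamoyl]quinic acid 1,5-lactone; 15 (E)-4-acetoxycinnamic acid
Product: 16 3-O-[(E)-3,4-diacetoxycinnamoyl]-4-O-[(E)-4-acetoxycinnamoyl]quinic acid 1,5-lactone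
Conditions: N,N'-dicyclohexylcarbodiimide, 4-(dimethylamino)pyridine (0.3 equiv), CH2Cl2, rt
Reagents that add atoms: none
Why: Steglich esterification of the only secondary hydroxyl left (axial C4-OH); the bridgehead tertiary C1-OH is much slower, and no stereocentre is touched.

Step 10
Reactants: 16 3-O-[(E)-3,4-diacetoxycinnamoyl]-4-O-[(E)-4-acetoxycinnamoyl]quinic acid 1,5-lactone
Product: 17 (1R,3R,4S,5R)-3-O-caffeoyl-4-O-p-coumaroylquinic acid (target)
Conditions: 2 M aq HCl-THF (1:3), argon, rt
Reagents that add atoms: water, O
Why: In this acid-catalysed hydrolysis the three aryl acetates and the strained bridged γ-lactone should cleave faster than the two conjugated secondary cinnamates, and the acidic medium suppresses acyl migration and leaves all stereocentres alone.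

## Compound list

1 | glyoxylic acid monohydrate | O=C(O)C(O)O | starting material
2 | trans-2-phenylcyclohexan-1-ol (one enantiomer; auxiliary stereochemistry not shown here or in its esters) | OC1CCCCC1c1ccccc1 | starting material
3 | trans-2-phenylcyclohexyl glyoxylate | O=CC(=O)OC1CCCCC1c1ccccc1 | intermediate
4 | 3-bromo-1-(trimethylsilyl)prop-1-yne | C[Si](C)(C)C#CCBr | starting material
5 | trans-2-phenylcyclohexyl 2-hydroxy-5-(trimethylsilyl)pent-4-ynoate, both carbinol epimers | C[Si](C)(C)C#CCC(O)C(=O)OC1CCCCC1c1ccccc1 | intermediate
6 | trans-2-phenylcyclohexyl (Z)-2-hydroxy-5-(trimethylsilyl)pent-4-enoate, both carbinol epimers | C[Si](C)(C)/C=C\CC(O)C(=O)OC1CCCCC1c1ccccc1 | intermediate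
7 | trans-2-phenylcyclohexyl (Z)-2-oxo-5-(trimethylsilyl)pent-4-enoate | C[Si](C)(C)/C=C\CC(=O)C(=O)OC1CCCCC1c1ccccc1 | intermediate
8 | trimethyl(vinyloxy)silane | C=CO[Si](C)(C)C | starting material
9 | trichlorotitanium alkoxide of trans-2-phenylcyclohexyl (2R,4Z)-2-hydroxy-2-(2-oxoethyl)-5-(trimethylsilyl)pent-4-enoate | O=CC[C@](O[Ti](Cl)(Cl)Cl)(C/C=C\[Si](C)(C)C)C(=O)OC1CCCCC1c1ccccc1 | intermediate
10 | trans-2-phenylcyclohexyl (1R,5R)-1,5-dihydroxycyclohex-3-ene-1-carboxylate | O[C@@]1(C(=O)OC2CCCCC2c2ccccc2)C[C@@H](O)C=CC1 | intermediate
11 | C4,C5-epoxide of 10, oxirane O cis to both hydroxyl groups | O[C@@]1(C(=O)OC2CCCCC2c2ccccc2)C[C@@H](O)[C@H]2O[C@H]2C1 | intermediate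
12 | (E)-3,4-diacetoxycinnamic acid | OC(=O)/C=C/c1ccc(OC(C)=O)c(OC(C)=O)c1 | starting material
13 | C3 (E)-3,4-diacetoxycinnamate of 11 | O[C@@]1(C(=O)OC2CCCCC2c2ccccc2)C[C@@H](OC(=O)/C=C/c2ccc(OC(C)=O)c(OC(C)=O)c2)[C@H]2O[C@H]2C1 | intermediate
14 | 3-O-[(E)-3,4-diacetoxycinnamoyl]quinic acid 1,5-lactone | O[C@@]12C[C@@H](OC(=O)/C=C/c3ccc(OC(C)=O)c(OC(C)=O)c3)[C@@H](O)[C@@H](C1)OC2=O | intermediate
15 | (E)-4-acetoxycinnamic acid | OC(=O)/C=C/c1ccc(OC(C)=O)cc1 | starting material
16 | 3-O-[(E)-3,4-diacetoxycinnamoyl]-4-O-[(E)-4-acetoxycinnamoyl]quinic acid 1,5-lactone | O[C@@]12C[C@@H](OC(=O)/C=C/c3ccc(OC(C)=O)c(OC(C)=O)c3)[C@@H](OC(=O)/C=C/c3ccc(OC(C)=O)cc3)[C@@H](C1)OC2=O | intermediate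
17 | (1R,3R,4S,5R)-3-O-caffeoyl-4-O-p-coumaroylquinic acid | O=C(/C=C/c1ccc(O)cc1)O[C@H]1[C@H](O)C[C@](O)(C(=O)O)C[C@H]1OC(=O)/C=C/c1ccc(O)c(O)c1 | target

## Step count and risks

Total steps: 10. Longest linear sequence: 10 steps (from 2 to 17).

**Step 5 (proposed new method).**
- What may go wrong:
  - The aldolate may undergo retro-aldol cleavage, or take up a second enol silane, before the weakly nucleophilic vinylsilane closes.
  - The vinylsilane may be protodesilylated.
  - Closure outside the chelate may erode the facial control at C3.
- Fallback with known chemistry, from 7 back to 10, making the two bonds one at a time: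
  - A TiCl4-mediated Mukaiyama aldol of 7 with [1-(tert-butylsulfanyl)vinyloxy]trimethylsilane should give the thioester F1 under the same auxiliary control.
  - Fukuyama reduction (Et3SiH, Pd/C) should give the hydroxy aldehyde F2.
  - Iododesilylation with N-iodosuccinimide in acetonitrile, with retention of geometry, should give the (Z)-vinyl iodide F3.
  - An intramolecular Nozaki-Hiyama-Kishi reaction (CrCl2, NiCl2 cat., DMF) should close the ring to 10.

**Step 8.**
- What may go wrong:
  - Trifluoroacetate or water may open the protonated oxirane at C4.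
  - The hindered alcohol may be expelled only slowly from the dioxocarbenium ion.
  - The C3 acyl group may shift to the freed C4-OH.
- Fallback, from 11 back to 14, which reverses the order of acylation and lactonisation:
  - Saponification of the auxiliary ester of 11 (LiOH, THF-H2O) should give the epoxy acid F4.
  - On acidification the free carboxyl opens the oxirane at C5 to give quinic acid 1,5-lactone F5.
  - The equatorial C3-OH of F5 is then esterified selectively with 12 (carbodiimide, low temperature), ahead of the axial C4-OH and the tertiary C1-OH, to give 14.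

**Step 10.**
- What may go wrong: slow lactone hydrolysis may leave time for loss or migration of the cinnamoyl groups.
- Fallback, from 16 to 17, in two orthogonal stages instead of one global solvolysis:
  - Neutral hydrazinolysis (hydrazine acetate, DMF, rt) removes only the aryl acetates and should give the triphenol lactone F6.
  - The single remaining labile group, the strained lactone, is then opened by a short exposure to dilute aqueous HCl in THF.

## Further compounds

F1 | step 5 | trans-2-phenylcyclohexyl (2R,4Z)-2-[2-(tert-butylsulfanyl)-2-oxoethyl]-2-hydroxy-5-(trimethylsilyl)pent-4-enoate | CC(C)(C)SC(=O)C[C@](O)(C/C=C\[Si](C)(C)C)C(=O)OC1CCCCC1c1ccccc1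
F2 | step 5 | trans-2-phenylcyclohexyl (2R,4Z)-2-hydroxy-2-(2-oxoethyl)-5-(trimethylsilyl)pent-4-enoate | O=CC[C@](O)(C/C=C\[Si](C)(C)C)C(=O)OC1CCCCC1c1ccccc1
F3 | step 5 | trans-2-phenylcyclohexyl (2R,4Z)-2-hydroxy-5-iodo-2-(2-oxoethyl)pent-4-enoate | O=CC[C@](O)(C/C=C\I)C(=O)OC1CCCCC1c1ccccc1
F4 | step 8 | free carboxylic acid of epoxide 11 | O[C@@]1(C(=O)O)C[C@@H](O)[C@H]2O[C@H]2C1
F5 | step 8 | quinic acid 1,5-lactone | O[C@@]12C[C@@H](O)[C@@H](O)[C@@H](C1)OC2=O
F6 | step 10 | 3-O-caffeoyl-4-O-p-coumaroylquinic acid 1,5-lactone | O[C@@]12C[C@@H](OC(=O)/C=C/c3ccc(O)c(O)c3)[C@@H](OC(=O)/C=C/c3ccc(O)cc3)[C@@H](C1)OC2=O
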